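Substrate is left over in Thursday's run: partner was charged at 55.0% of the substrate, and the target, at 47.1% after 6.00 h, rose by 1.7 percentage points over the last interval. Taking that partner as spent, 85.6% of it stands as target, a reading called the keep here.

| setting | Thursday's | Sunday's | Tuesday's | noon | spring |
|---|---|---|---|---|---|
| substrate | 20 mM | 20 mM | 20 mM | 20 mM | 20 mM |
| partner | 11 mM | 20 mM | 10 mM | 10.0 mM | 15.0 mM |
| free catalyst | 0.20 mM | 0.20 mM | 0.13 mM | 0.20 mM | 0.050 mM |
| remark | run made earlier | run made earlier | run made earlier |  |  |
| time |  |  |  | 8.0 h | 8.0 h |

| Thursday's: time / h | Thursday's: target / % | Sunday's: time / h | Sunday's: target / % | Tuesday's: time / h | Tuesday's: target / % |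
|---|---|---|---|---|---|
| 1.33 | 23.7 | 0.417 | 8.8 | 1.33 | 15.8 |
| 3.00 | 40.3 | 1.00 | 22.8 | 3.00 | 29.0 |
| 4.00 | 45.4 | 2.50 | 46.0 | 4.00 | 36.3 |
| 6.00 | 47.1 | 6.00 | 77.8 | 6.00 | 40.3 |

(scatter of a reading: 1 percentage point)

1. the winner by amount of target, in percent of the substrate charged; "neither" if no more than 2 percentage points parts them (noon / spring / neither)
2. how much target is there at the end, in percent of the substrate charged: noon
3. how much target is there at the end, in percent of the substrate charged: spring



Thursday's first reading gives 17.8 h⁻¹ as the turnover rate, target made per catalyst per hour. Tuesday's, with less catalyst, gives 18.3 h⁻¹, so the rate reads as first order in catalyst. Sunday's, with partner equal to substrate, gives 1.28 times Thursday's.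

The ladder follows. One turnover takes 3.37 min. Noon's partner, 50.0% of the substrate charge, lasts 2.81 h at this rate, longer than one turnover and less than the 8.0 h allowed. It is therefore the limiting reagent, and the keep on that charge gives 42.8%. Spring's partner lasts 16.8 h, longer than the time allowed, so the catalyst sets the pace. At 0.250% of the substrate charge it passes 35.6% of that charge, and the keep leaves 30.5%. Noon leads by 12 points, against a margin of 2 points.

The forecast also names noon, with 42.5% and 37%, the second higher than this reckoning, on the ground that “partner hardly matters until it runs low”.

The flask gives noon: 43.2% for noon and 32.8% for spring.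

    catalyst intermediate B → free catalyst + target (k = 63.0 h⁻¹)
    partner + catalyst intermediate A → catalyst intermediate B (k = 6500 L mol⁻¹ h⁻¹)
    substrate + free catalyst → catalyst intermediate A (k = 2800 L mol⁻¹ h⁻¹)
    substrate + target → side product (k = 2.30 L mol⁻¹ h⁻¹)

Each turnover spends one partner, and spring spent 50.2% of its charge, which is 18.8 h⁻¹ per catalyst against the 17.8 h⁻¹ read from Thursday. The neighbour flask is spring with 38 mM of partner, or 1.90 equiv, above Sunday's charge. Its turnover rate is therefore taken as 17.8 h⁻¹ times Sunday's 1.28, which passes 45.6% of the substrate charge, and the keep leaves 39.0%. That flask gives 39.1% of target, with 77% of its partner still there.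

The runs are calculated with made-up constants.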